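## Analysis of the target

Target 25 is a dimeric flavan-3-ol. Two 5-deoxy flavan units are joined by one C–C bond from C4 of the upper unit to C6 of the lower unit. The upper unit has ring A (7-hydroxy benzo ring), pyran ring C and ring B (4-hydroxyphenyl on C2). The lower unit has ring D (7-hydroxy benzo ring), pyran ring F and ring E (3,4-dihydroxyphenyl on C2), and its C4 is a plain methylene.

There are five stereocentres. Upper C2 (R), C3 (S) and C4 (R) are contiguous and all-trans: ring B and ring D lie on one face of ring C, the C3 hydroxyl on the other. Lower C2 (S) and C3 (S) are 2,3-cis. The two C2 aryl groups belong to opposite enantiomeric series, so the two heterocycles need independent absolute control.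

Sensitive features are the six phenols (one an oxidisable catechol), the two benzylic aryl ether bonds O1–C2, the doubly benzylic C4–H and C4–C6 bonds of the upper unit (acid, oxidants), and the base-lability of flavanoid C2 centres through ring opening. The hard points are the site of the interflavan bond (C6, not C8, of ring D), the upper stereotriad, and a cis lower unit whose C3 oxygen sits on the more hindered face.

The strategy rests on one feature. Lower C4 is a CH2 bonded to C4a, and C4a is ortho to the ring oxygen O1 (on C8a) and para to the C7 oxygen. The chain O1–C2(ring E)–C3–C4 is therefore the chain of an aryl propargyl ether of ring D, and ring F can be closed by forming C4–C4a.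

## Retrosynthetic reasoning

**25 ⇒ 24.** All eight hydroxyl groups except the two that are never protected are carried as benzyl ethers; the six O–benzyl bonds are cut together at the end. One neutral hydrogenolysis avoids acid or base on the free polyphenol.

**24 ⇒ 23 ⇒ 22.** The lower C3–H bond is cut. The cis alcohol 24 comes from ketone 23 by hydride delivery to the face opposite ring E, and 23 from the trans alcohol 22. The detour is accepted because alkene hydration anti to ring E gives the trans isomer naturally, while the oxidation–reduction pair is the reliable way to the cis series.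

**22 ⇒ 20.** The lower C3–O bond is traced to the C3=C4 double bond of 2H-chromene 20. The forward hydroboration must place boron on C3 (hydrogen on benzylic C4) and add anti to ring E.

**20 ⇒ 19 (key disconnection).** The lower C4–C4a bond is cut, which opens ring F to aryl propargyl ether 19 with the propargylic carbon as C2. This is the only ring F bond whose formation leaves C2 untouched and turns a phenol oxygen of ring D into O1. The forward step must close 6-endo onto the ring D carbon para to the C7 benzyloxy group.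

**19 ⇒ 15 + 18.** The O1–C2 bond is cut between phenol 15 and racemic propargylic acetate 18. This is the convergent join of the upper unit with the ring E fragment. The forward etherification must set C2 under catalyst control; 18 comes in two steps from aldehyde 16 through alcohol 17.

**15 ⇒ 14 ⇒ 13.** These are protecting-group adjustments only: the ring D silyl ether is cut to free the one phenol that becomes O1, after the upper C3 hydroxyl of 13 is capped as a benzyl ether so that it stays out of the later oxidation.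

**13 ⇒ 11.** The upper C3–O and C4–H bonds are traced to the C3=C4 alkene of 4-aryl-2H-chromene 11. One syn addition anti to ring B sets both C3 and C4 relative to C2 in the all-trans sense.

**11 ⇒ 10 ⇒ 4 + 7.** The upper C4–ring D bond is cut between flavanone 4 and aryl bromide 7 (through aryl metal species 8 and 9 and carbinol 10). The position of bromine in 7 fixes the interflavan bond at the carbon that becomes lower C6, so no Friedel–Crafts regiochemistry arises.

**7 ⇒ 6 ⇒ 5.** The two O–protecting-group bonds of ring D are cut in turn. The oxygen para to bromine (future O1) carries a temporary silyl group, and the oxygen ortho to bromine (future C7–O) a permanent benzyl group.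

**4 ⇒ 2 + 3; 2 ⇒ 1.** The C2–ring B bond is cut between chromone 2 and boronic acid 3. The forward conjugate arylation sets upper C2, the only stereocentre of the upper unit needing a chiral catalyst. 2 is the benzyl ether of 1.

## Alternatives that were turned down

**Alternative 1: ring F by aminocatalytic ortho-quinone methide annulation.**
- Disconnection: lower C3–C4 and the O1–C2 lactol bond.
- Forward key step: base releases an ortho-quinone methide from the ring D ortho-hydroxybenzyl sulfone A1. The enamine formed from aldehyde A2 and a diarylprolinol silyl ether adds to the methide carbon (C3–C4), and the phenol closes onto the aldehyde to give lactol A3.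
- For: the lower C3 oxygen is installed with its absolute configuration by the catalyst, with no hydroboration regiochemistry and no redox inversion. On this point it is stronger than the chosen route, which sets lower C3 by substrate control in three steps.
- Against: A3 still lacks ring E. The aryl group must be added to the lactol carbon and the ring re-formed at a benzylic centre, where an oxocarbenium or open-chain cyclisation tends to place the aryl trans to the C3 substituent, while 25 needs cis. A1 also needs a selective ortho-functionalisation of ring D (about three steps from 15), so the count after 15 is longer.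
- Comparison: the chosen route fixes C2 by a catalyst before the ring exists and obtains cis by a hydride reduction of known facial preference.

**Alternative 2: ring A grown by benzannulation from an acyclic triad.**
- Disconnection: upper C8a–C8, C7–C6 and C8a–C4a.
- Forward key step: photochemical Wolff rearrangement of diazomethyl enone A4 gives a vinylketene. This combines with siloxyalkyne A5 by [2+2] cycloaddition, 4π opening and 6π closure to give phenol A6 (free C8a hydroxyl, C7 silyl ether).
- For: the substitution pattern of ring A is unambiguous, the C8a hydroxyl is born differentiated, and no aryl metal addition to an enolisable flavanone is needed. On these points it is as strong as or stronger than the chosen route.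
- Against: ring A is the simplest part of 25 and is bought ready-made in 1. A4 must carry the whole lower flavan and the upper stereocentres through diazoketone chemistry, with C4 allylic, benzylic and γ to the carbonyl and so prone to epimerisation. The photolysis is run on a substrate with many aryl chromophores. Ring C must still be closed at benzylic C2 with control. The step count is by far the longest.
- Comparison: the chosen route is much shorter and spends its effort only on bonds that cannot be bought.

**Alternative 3: ring C in one step by ortho-quinone methide cycloaddition.**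
- Disconnection: upper O1–C2 and C3–C4.
- Forward key step: a chiral phosphoric acid dehydrates ortho-hydroxybenzhydrol A7 to an ortho-quinone methide, which takes up alkenylboronate A8 in an oxa-[4+2] cycloaddition to give 3-boryl-2,4-diarylchroman A9. Stereoretentive C–B oxidation would then give the C3 hydroxyl.
- For: highly convergent. The three upper stereocentres are set in one operation and the complete lower flavan is attached beforehand. In convergence and in stereocentres per step it is stronger than the chosen route.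
- Against: A7 requires a separately made, enantiopure 2,3-cis lower flavan metallated selectively at C6 (C6 versus C8 is not reliable for a 7-oxygenated chroman). A8 is a weakly nucleophilic 2π partner for a methide stabilised by only one para oxygen. The acid must override the facial bias of the large chiral substituent on the methide carbon, and the methide geometry decides the C4 relative configuration.
- Comparison: in the chosen route the 4→6 connectivity is built into 7, each stereocentre arises from one well-understood event, and the lower heterocycle is grown in place.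

Key step: step 13

Assumption: the ligand enantiomers named in steps 2 and 12 are those expected, from the usual models of these catalyst families, to give the (2S) flavanone and the (R) propargylic ether; if the sense of induction proves opposite, the mirror-image ligand is used.

Remark on descriptors: the geometry at the upper unit never changes after step 7. The CIP label of upper C4 is R in 13–15, 19 and 25 but S in 20–24, only because ring closure on ring D changes substituent ranking. Likewise upper C2 is S in 4–11 and R from 13 on, and lower C2 is R in 19–20 and S from 22 on.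

## Route

Step 1
Reactants: 1 7-hydroxy-4H-chromen-4-one
Product: 2 7-(benzyloxy)-4H-chromen-4-one
Conditions: BnBr, K2CO3, acetone, 55 °C
Reagents that add atoms: benzyl bromide, BrCc1ccccc1
Why: Williamson etherification of the only acidic hydroxyl; carbonate in acetone does not open the pyranone ring, and the benzyl ether is the permanent phenol protection removed in step 17.

Step 2
Reactants: 2 7-(benzyloxy)-4H-chromen-4-one; 3 4-(benzyloxy)phenylboronic acid
Product: 4 (2S)-7-(benzyloxy)-2-[4-(benzyloxy)phenyl]chroman-4-one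
Conditions: Pd(OCOCF3)2 (5 mol %), (R)-t-BuPyOx [(R)-4-tert-butyl-2-(pyridin-2-yl)-4,5-dihydrooxazole] (6 mol %), NH4PF6 (30 mol %), H2O (5 equiv), ClCH2CH2Cl, 60 °C
Reagents that add atoms: none
Why: Enantioselective conjugate arylation of a chromone by a cationic divalent palladium pyridine–oxazoline catalyst: transmetallation from boron, enantioface-selective insertion of C2=C3 into the aryl–palladium bond and protonolysis of the palladium enolate by water give the flavanone. The tert-butyl group of the ligand differentiates the faces of the bound chromone and should set C2 as S.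

Step 3
Reactants: 5 4-bromoresorcinol (4-bromobenzene-1,3-diol)
Product: 6 2-bromo-5-[(triisopropylsilyl)oxy]phenol
Conditions: i-Pr3SiCl (1.0 equiv), imidazole, CH2Cl2, 0 °C
Reagents that add atoms: chlorotriisopropylsilane, CC(C)[Si](Cl)(C(C)C)C(C)C
Why: Silylation with a bulky chlorosilane is governed by access to oxygen: the hydroxyl next to bromine is shielded and less nucleophilic, so the remote hydroxyl should react first. Any regioisomer or bis-silyl ether is removed by chromatography.

Step 4
Reactants: 6 2-bromo-5-[(triisopropylsilyl)oxy]phenol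
Product: 7 [3-(benzyloxy)-4-bromophenoxy]triisopropylsilane
Conditions: BnBr, K2CO3, acetone, 50 °C
Reagents that add atoms: benzyl bromide, BrCc1ccccc1
Why: Williamson benzylation of the remaining ortho-bromophenol; the triisopropylsilyl aryl ether tolerates carbonate in an aprotic solvent. The two ring D oxygens are now differentiated (benzyl permanent, silyl temporary).

Step 5
Reactants: 7 [3-(benzyloxy)-4-bromophenoxy]triisopropylsilane; 4 (2S)-7-(benzyloxy)-2-[4-(benzyloxy)phenyl]chroman-4-one
Product: 10 (2S)-7-(benzyloxy)-2-[4-(benzyloxy)phenyl]-4-{2-(benzyloxy)-4-[(triisopropylsilyl)oxy]phenyl}chroman-4-ol (C4 epimers), via aryllithium 8 (not isolated), via arylcerium dichloride 9 (not isolated)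
Conditions: n-BuLi, THF, −78 °C; anhydrous CeCl3, THF, −78 °C; then 4, −78 → −40 °C; H2O
Reagents that add atoms: none
Why: Bromine–lithium exchange and transmetallation give an organocerium reagent whose low basicity and high oxophilicity favour 1,2-addition to the enolisable, electron-rich aryl ketone over deprotonation at C3, which could open ring C by β-elimination of the phenoxide and endanger C2. The configuration of the new carbinol carbon is irrelevant because it becomes sp2 in step 6.

Step 6
Reactants: 10 (2S)-7-(benzyloxy)-2-[4-(benzyloxy)phenyl]-4-{2-(benzyloxy)-4-[(triisopropylsilyl)oxy]phenyl}chroman-4-ol (C4 epimers)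
Product: 11 (2S)-7-(benzyloxy)-2-[4-(benzyloxy)phenyl]-4-{2-(benzyloxy)-4-[(triisopropylsilyl)oxy]phenyl}-2H-chromene
Conditions: pyridinium p-toluenesulfonate (10 mol %), toluene, 4 Å molecular sieves, 40 °C, dark
Reagents that add atoms: none
Why: Acid-catalysed E1 dehydration through a doubly benzylic cation stabilised by the para oxygens of rings A and D, so a weak acid suffices and only C3 can lose a proton, giving the C3=C4 alkene. Mild acid and exclusion of light protect C2 from ionisation and from electrocyclic ring opening of the chromene.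

Step 7
Reactants: 11 (2S)-7-(benzyloxy)-2-[4-(benzyloxy)phenyl]-4-{2-(benzyloxy)-4-[(triisopropylsilyl)oxy]phenyl}-2H-chromene
Product: 13 (2R,3S,4R)-7-(benzyloxy)-2-[4-(benzyloxy)phenyl]-4-{2-(benzyloxy)-4-[(triisopropylsilyl)oxy]phenyl}chroman-3-ol, via C3 alkylborane 12 (not isolated)
Conditions: BH3·THF, THF, 0 °C → rt; then NaBO3·4H2O, THF/H2O, rt
Reagents that add atoms: sodium perborate, [Na+].[Na+].O[B-]1(O)OO[B-](O)(O)OO1
Why: Hydroboration–oxidation of a trisubstituted styrene-type alkene: boron goes to C3 and hydrogen to the diaryl-substituted C4 (steric and electronic control agree), with syn addition on the face of ring C opposite ring B. The C3 oxygen therefore ends trans to ring B and ring D is pushed to the face of ring B (2,3-trans-3,4-trans). C–B oxidation is retentive and perborate is mild enough for the aryl silyl ether.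

Step 8
Reactants: 13 (2R,3S,4R)-7-(benzyloxy)-2-[4-(benzyloxy)phenyl]-4-{2-(benzyloxy)-4-[(triisopropylsilyl)oxy]phenyl}chroman-3-ol
Product: 14 (2R,3S,4R)-3,7-bis(benzyloxy)-2-[4-(benzyloxy)phenyl]-4-{2-(benzyloxy)-4-[(triisopropylsilyl)oxy]phenyl}chromane
Conditions: NaH, BnBr, n-Bu4NI (cat.), THF, 0 °C → rt
Reagents that add atoms: benzyl bromide, BrCc1ccccc1
Why: Williamson benzylation of the secondary alkoxide; capping upper C3–OH keeps it out of the oxidation of step 15. In THF without a polar cosolvent the bulky aryl silyl ether should not be attacked.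

Step 9
Reactants: 14 (2R,3S,4R)-3,7-bis(benzyloxy)-2-[4-(benzyloxy)phenyl]-4-{2-(benzyloxy)-4-[(triisopropylsilyl)oxy]phenyl}chromane
Product: 15 3-(benzyloxy)-4-{(2R,3S,4R)-3,7-bis(benzyloxy)-2-[4-(benzyloxy)phenyl]chroman-4-yl}phenol
Conditions: n-Bu4NF, AcOH, THF, 0 °C
Reagents that add atoms: none
Why: Fluoride-induced cleavage of the aryl silyl ether, driven by the strong Si–F bond; the acetic acid buffer keeps the liberated phenoxide quiet and benzyl ethers are inert.

Step 10
Reactants: 16 3,4-bis(benzyloxy)benzaldehyde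
Product: 17 rac-1-[3,4-bis(benzyloxy)phenyl]prop-2-yn-1-ol
Conditions: HC≡CMgBr, THF, 0 °C; then H2O
Reagents that add atoms: ethynylmagnesium bromide, C#C[Mg]Br
Why: 1,2-Addition of an alkynyl Grignard reagent to an aromatic aldehyde; the alcohol is deliberately racemic because the stereocentre is re-created under catalyst control in step 12.

Step 11
Reactants: 17 rac-1-[3,4-bis(benzyloxy)phenyl]prop-2-yn-1-ol
Product: 18 rac-1-[3,4-bis(benzyloxy)phenyl]prop-2-yn-1-yl acetate
Conditions: Ac2O, Et3N, 4-(dimethylamino)pyridine (cat.), CH2Cl2, 0 °C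
Reagents that add atoms: acetic anhydride, CC(=O)OC(C)=O
Why: Nucleophile-catalysed acylation turns the hydroxyl into the leaving group needed for copper allenylidene formation; it is run cold because the electron-rich benzylic–propargylic acetate ionises easily.

Step 12
Reactants: 15 3-(benzyloxy)-4-{(2R,3S,4R)-3,7-bis(benzyloxy)-2-[4-(benzyloxy)phenyl]chroman-4-yl}phenol; 18 rac-1-[3,4-bis(benzyloxy)phenyl]prop-2-yn-1-yl acetate
Product: 19 (2R,3S,4R)-3,7-bis(benzyloxy)-2-[4-(benzyloxy)phenyl]-4-[2-(benzyloxy)-4-{(1R)-1-[3,4-bis(benzyloxy)phenyl]prop-2-yn-1-yloxy}phenyl]chromane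
Conditions: (CuOSO2CF3)2·C6H6 (5 mol %), (S,S)-Ph-pybox [2,6-bis((4S)-4-phenyl-4,5-dihydrooxazol-2-yl)pyridine] (12 mol %), i-Pr2NEt, 18 (1.5 equiv), CH2Cl2, −20 °C
Reagents that add atoms: none
Why: Copper-catalysed enantioselective propargylic etherification: amine and monovalent copper give a copper acetylide of 18, loss of acetate forms a copper allenylidene held in the chiral pybox pocket, and the phenoxide of 15 attacks the γ-carbon on the open face before protonation returns the terminal alkyne. Both enantiomers of 18 converge on the same planar intermediate, so the ligand alone should set the new centre as R; the stereocentres of 15 lie far from the reacting oxygen.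

Step 13
Reactants: 19 (2R,3S,4R)-3,7-bis(benzyloxy)-2-[4-(benzyloxy)phenyl]-4-[2-(benzyloxy)-4-{(1R)-1-[3,4-bis(benzyloxy)phenyl]prop-2-yn-1-yloxy}phenyl]chromane
Product: 20 (2R)-7-(benzyloxy)-2-[3,4-bis(benzyloxy)phenyl]-6-{(2R,3S,4S)-3,7-bis(benzyloxy)-2-[4-(benzyloxy)phenyl]chroman-4-yl}-2H-chromene
Conditions: Ph3PAuNTf2 (3 mol %), CH2Cl2 (0.02 M), rt, dark
Reagents that add atoms: none
Why: The cationic monovalent gold fragment [Ph3PAu]+ binds the terminal alkyne of 19 and makes it electrophilic; ring D attacks the terminal alkyne carbon with its carbon ortho to the ether oxygen and para to the C7 benzyloxy group, and the arenium/vinylgold intermediate rearomatises by proton loss and is released by protodeauration as the C3=C4 alkene. The closest known reaction type is the gold- or platinum-catalysed intramolecular hydroarylation of aryl propargyl ethers to 2H-chromenes. Ring F is closed in the 6-endo-dig mode (C4–C4a bond); the 5-exo-dig mode, which would give a 3-methylene-2,3-dihydrobenzofuran, is disfavoured because the aryl carbon cannot reach the internal alkyne carbon of the short O–C–C tether without strain. No stereocentre is created: C2 already carries ring E with the configuration from step 12, no bond to it is made or broken, and the non-ionising medium at room temperature should leave it untouched. The step needs regioselectivity between the two positions ortho to the ether oxygen: the future C4a is unhindered and para-activated by the C7 benzyloxy group, whereas the future C8 lies between two oxygens and is screened by the C7 benzyl group, which the bulky flavanyl substituent on its other side forces towards C8. Chemoselectivity over the other electron-rich arenes comes from intramolecularity and dilution, and light is excluded so that the chromene does not ring-open.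

Step 14
Reactants: 20 (2R)-7-(benzyloxy)-2-[3,4-bis(benzyloxy)phenyl]-6-{(2R,3S,4S)-3,7-bis(benzyloxy)-2-[4-(benzyloxy)phenyl]chroman-4-yl}-2H-chromene
Product: 22 (2S,3R)-7-(benzyloxy)-2-[3,4-bis(benzyloxy)phenyl]-6-{(2R,3S,4S)-3,7-bis(benzyloxy)-2-[4-(benzyloxy)phenyl]chroman-4-yl}chroman-3-ol, via lower C3 alkylborane 21 (not isolated)
Conditions: BH3·THF, THF, 0 °C → rt; then NaOH, H2O2, H2O, 0 °C
Reagents that add atoms: hydrogen peroxide, OO
Why: Hydroboration–oxidation of the 2H-chromene: hydrogen goes to benzylic C4, whose developing positive charge is stabilised by the electron-rich ring D, and boron to C3 (charge at C3 would be destabilised by the adjacent C2–O bond). Addition occurs anti to ring E, so retentive oxidation gives the 2,3-trans alcohol, which is corrected in steps 15 and 16.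

Step 15
Reactants: 22 (2S,3R)-7-(benzyloxy)-2-[3,4-bis(benzyloxy)phenyl]-6-{(2R,3S,4S)-3,7-bis(benzyloxy)-2-[4-(benzyloxy)phenyl]chroman-4-yl}chroman-3-ol
Product: 23 (2S)-7-(benzyloxy)-2-[3,4-bis(benzyloxy)phenyl]-6-{(2R,3S,4S)-3,7-bis(benzyloxy)-2-[4-(benzyloxy)phenyl]chroman-4-yl}chroman-3-one
Conditions: Dess–Martin periodinane, CH2Cl2, rt; crude used directly
Reagents that add atoms: none
Why: Dess–Martin oxidation of the only free hydroxyl under near-neutral, non-enolising conditions gives the flavan-3-one. The ketone is used at once because C2 (between carbonyl, oxygen and aryl) and C4 are enolisable.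

Step 16
Reactants: 23 (2S)-7-(benzyloxy)-2-[3,4-bis(benzyloxy)phenyl]-6-{(2R,3S,4S)-3,7-bis(benzyloxy)-2-[4-(benzyloxy)phenyl]chroman-4-yl}chroman-3-one
Product: 24 (2S,3S)-7-(benzyloxy)-2-[3,4-bis(benzyloxy)phenyl]-6-{(2R,3S,4S)-3,7-bis(benzyloxy)-2-[4-(benzyloxy)phenyl]chroman-4-yl}chroman-3-ol
Conditions: LiBH(s-Bu)3, LiBr, THF, −78 °C; then H2O
Reagents that add atoms: none
Why: A bulky trialkylborohydride approaches the carbonyl from the face opposite ring E on C2, so the hydroxyl ends cis to ring E. Low temperature and the weakly basic reagent keep C2 from epimerising; this oxidation–reduction pair is the standard 2,3-trans to 2,3-cis inversion of protected flavan-3-ols.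

Step 17
Reactants: 24 (2S,3S)-7-(benzyloxy)-2-[3,4-bis(benzyloxy)phenyl]-6-{(2R,3S,4S)-3,7-bis(benzyloxy)-2-[4-(benzyloxy)phenyl]chroman-4-yl}chroman-3-ol
Product: 25 (2R,3S,4R)-4-[(2S,3S)-2-(3,4-dihydroxyphenyl)-3,7-dihydroxychroman-6-yl]-2-(4-hydroxyphenyl)chromane-3,7-diol
Conditions: H2 (1 atm), Pd(OH)2/C, THF/MeOH (1:1), rt
Reagents that add atoms: none
Why: Hydrogenolysis of the six benzyl ethers over Pd(OH)2/C under neutral conditions; the benzylic ring C–O bonds of the chromans and the interflavan bond are cleaved much more slowly at 1 atm, so the reaction is stopped at full debenzylation.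

## Compound list

1 | 7-hydroxy-4H-chromen-4-one | O=c1ccoc2cc(O)ccc12 | starting material
2 | 7-(benzyloxy)-4H-chromen-4-one | O=c1ccoc2cc(OCc3ccccc3)ccc12 | intermediate
3 | 4-(benzyloxy)phenylboronic acid | OB(O)c1ccc(OCc2ccccc2)cc1 | starting material
4 | (2S)-7-(benzyloxy)-2-[4-(benzyloxy)phenyl]chroman-4-one | c1ccccc1COc1ccc([C@H]2Oc3cc(OCc4ccccc4)ccc3C(=O)C2)cc1 | intermediate
5 | 4-bromoresorcinol (4-bromobenzene-1,3-diol) | Oc1ccc(Br)c(O)c1 | starting material
6 | 2-bromo-5-[(triisopropylsilyl)oxy]phenol | Oc1cc(O[Si](C(C)C)(C(C)C)C(C)C)ccc1Br | intermediate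
7 | [3-(benzyloxy)-4-bromophenoxy]triisopropylsilane | CC(C)[Si](Oc1ccc(Br)c(OCc2ccccc2)c1)(C(C)C)C(C)C | intermediate
8 | {2-(benzyloxy)-4-[(triisopropylsilyl)oxy]phenyl}lithium (aryllithium) | [Li]c1ccc(O[Si](C(C)C)(C(C)C)C(C)C)cc1OCc1ccccc1 | intermediate (not isolated)
9 | dichloro{2-(benzyloxy)-4-[(triisopropylsilyl)oxy]phenyl}cerium (arylcerium dichloride) | Cl[Ce](Cl)c1ccc(O[Si](C(C)C)(C(C)C)C(C)C)cc1OCc1ccccc1 | intermediate (not isolated)
10 | (2S)-7-(benzyloxy)-2-[4-(benzyloxy)phenyl]-4-{2-(benzyloxy)-4-[(triisopropylsilyl)oxy]phenyl}chroman-4-ol (C4 epimers) | c1ccccc1COc1ccc([C@H]2Oc3cc(OCc4ccccc4)ccc3C(O)(c3ccc(O[Si](C(C)C)(C(C)C)C(C)C)cc3OCc3ccccc3)C2)cc1 | intermediate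
11 | (2S)-7-(benzyloxy)-2-[4-(benzyloxy)phenyl]-4-{2-(benzyloxy)-4-[(triisopropylsilyl)oxy]phenyl}-2H-chromene | c1ccccc1COc1ccc([C@H]2Oc3cc(OCc4ccccc4)ccc3C(c3ccc(O[Si](C(C)C)(C(C)C)C(C)C)cc3OCc3ccccc3)=C2)cc1 | intermediate
12 | C3 alkylborane of 11 (BH2 on C3 trans to ring B, H on C4 cis to boron) | c1ccccc1COc1ccc([C@H]2Oc3cc(OCc4ccccc4)ccc3[C@@H](c3ccc(O[Si](C(C)C)(C(C)C)C(C)C)cc3OCc3ccccc3)[C@@H]2B)cc1 | intermediate (not isolated)
13 | (2R,3S,4R)-7-(benzyloxy)-2-[4-(benzyloxy)phenyl]-4-{2-(benzyloxy)-4-[(triisopropylsilyl)oxy]phenyl}chroman-3-ol | c1ccccc1COc1ccc([C@H]2Oc3cc(OCc4ccccc4)ccc3[C@@H](c3ccc(O[Si](C(C)C)(C(C)C)C(C)C)cc3OCc3ccccc3)[C@@H]2O)cc1 | intermediate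
14 | (2R,3S,4R)-3,7-bis(benzyloxy)-2-[4-(benzyloxy)phenyl]-4-{2-(benzyloxy)-4-[(triisopropylsilyl)oxy]phenyl}chromane | c1ccccc1COc1ccc([C@H]2Oc3cc(OCc4ccccc4)ccc3[C@@H](c3ccc(O[Si](C(C)C)(C(C)C)C(C)C)cc3OCc3ccccc3)[C@@H]2OCc2ccccc2)cc1 | intermediate
15 | 3-(benzyloxy)-4-{(2R,3S,4R)-3,7-bis(benzyloxy)-2-[4-(benzyloxy)phenyl]chroman-4-yl}phenol | c1ccccc1COc1ccc([C@H]2Oc3cc(OCc4ccccc4)ccc3[C@@H](c3ccc(O)cc3OCc3ccccc3)[C@@H]2OCc2ccccc2)cc1 | intermediate
16 | 3,4-bis(benzyloxy)benzaldehyde | O=Cc1ccc(OCc2ccccc2)c(OCc2ccccc2)c1 | starting material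
17 | rac-1-[3,4-bis(benzyloxy)phenyl]prop-2-yn-1-ol | C#CC(O)c1ccc(OCc2ccccc2)c(OCc2ccccc2)c1 | intermediate
18 | rac-1-[3,4-bis(benzyloxy)phenyl]prop-2-yn-1-yl acetate | C#CC(OC(C)=O)c1ccc(OCc2ccccc2)c(OCc2ccccc2)c1 | intermediate
19 | (2R,3S,4R)-3,7-bis(benzyloxy)-2-[4-(benzyloxy)phenyl]-4-[2-(benzyloxy)-4-{(1R)-1-[3,4-bis(benzyloxy)phenyl]prop-2-yn-1-yloxy}phenyl]chromane | c1ccccc1COc1ccc([C@H]2Oc3cc(OCc5ccccc5)ccc3[C@@H](c3ccc(O[C@H](C#C)c4ccc(OCc5ccccc5)c(OCc5ccccc5)c4)cc3OCc5ccccc5)[C@@H]2OCc5ccccc5)cc1 | intermediate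
20 | (2R)-7-(benzyloxy)-2-[3,4-bis(benzyloxy)phenyl]-6-{(2R,3S,4S)-3,7-bis(benzyloxy)-2-[4-(benzyloxy)phenyl]chroman-4-yl}-2H-chromene | c1ccccc1COc1ccc([C@H]2Oc3cc(OCc5ccccc5)ccc3[C@@H](c3cc4c(cc3OCc5ccccc5)O[C@@H](c3ccc(OCc5ccccc5)c(OCc5ccccc5)c3)C=C4)[C@@H]2OCc5ccccc5)cc1 | intermediate
21 | lower C3 alkylborane of 20 (BH2 on lower C3 trans to ring E) | c1ccccc1COc1ccc([C@H]2Oc3cc(OCc5ccccc5)ccc3[C@@H](c3cc4c(cc3OCc5ccccc5)O[C@@H](c3ccc(OCc5ccccc5)c(OCc5ccccc5)c3)[C@H](B)C4)[C@@H]2OCc5ccccc5)cc1 | intermediate (not isolated)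
22 | (2S,3R)-7-(benzyloxy)-2-[3,4-bis(benzyloxy)phenyl]-6-{(2R,3S,4S)-3,7-bis(benzyloxy)-2-[4-(benzyloxy)phenyl]chroman-4-yl}chroman-3-ol | c1ccccc1COc1ccc([C@H]2Oc3cc(OCc5ccccc5)ccc3[C@@H](c3cc4c(cc3OCc5ccccc5)O[C@@H](c3ccc(OCc5ccccc5)c(OCc5ccccc5)c3)[C@H](O)C4)[C@@H]2OCc5ccccc5)cc1 | intermediate
23 | (2S)-7-(benzyloxy)-2-[3,4-bis(benzyloxy)phenyl]-6-{(2R,3S,4S)-3,7-bis(benzyloxy)-2-[4-(benzyloxy)phenyl]chroman-4-yl}chroman-3-one | c1ccccc1COc1ccc([C@H]2Oc3cc(OCc5ccccc5)ccc3[C@@H](c3cc4c(cc3OCc5ccccc5)O[C@@H](c3ccc(OCc5ccccc5)c(OCc5ccccc5)c3)C(=O)C4)[C@@H]2OCc5ccccc5)cc1 | intermediate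
24 | (2S,3S)-7-(benzyloxy)-2-[3,4-bis(benzyloxy)phenyl]-6-{(2R,3S,4S)-3,7-bis(benzyloxy)-2-[4-(benzyloxy)phenyl]chroman-4-yl}chroman-3-ol | c1ccccc1COc1ccc([C@H]2Oc3cc(OCc5ccccc5)ccc3[C@@H](c3cc4c(cc3OCc5ccccc5)O[C@@H](c3ccc(OCc5ccccc5)c(OCc5ccccc5)c3)[C@@H](O)C4)[C@@H]2OCc5ccccc5)cc1 | intermediate
25 | (2R,3S,4R)-4-[(2S,3S)-2-(3,4-dihydroxyphenyl)-3,7-dihydroxychroman-6-yl]-2-(4-hydroxyphenyl)chromane-3,7-diol | Oc1ccc([C@H]2Oc3cc(O)ccc3[C@@H](c3cc4c(cc3O)O[C@@H](c3ccc(O)c(O)c3)[C@@H](O)C4)[C@@H]2O)cc1 | target

## Step count and risks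

Total step count: 17. Longest linear sequence: 13 steps (steps 1, 2, 5, 6, 7, 8, 9, 12, 13, 14, 15, 16, 17; the branch from 5 through steps 3 and 4 is equally long).

Least certain steps:

**Step 13 (key step).** The likely failures are partial closure at the ring D carbon between the two oxygens, and ionisation of the benzylic–propargylic C–O bond by the Lewis-acidic catalyst or adventitious acid, which would erode the configuration at C2 or cleave the ether. The terminal alkyne may also tie up gold as an acetylide and stall turnover. The fallback sets out from 15 and returns at 20, replacing the arene attack by olefin metathesis. Magnesium-directed ortho-formylation of 15 (MgCl2, Et3N, paraformaldehyde) at the open position para to the benzyloxy group would give 4-(benzyloxy)-5-{(2R,3S,4S)-3,7-bis(benzyloxy)-2-[4-(benzyloxy)phenyl]chroman-4-yl}-2-hydroxybenzaldehyde F1. Wittig methylenation with excess Ph3P=CH2 would give 5-(benzyloxy)-4-{(2R,3S,4S)-3,7-bis(benzyloxy)-2-[4-(benzyloxy)phenyl]chroman-4-yl}-2-vinylphenol F2. The copper-catalysed etherification of step 12 with 18 would give (2R,3S,4S)-3,7-bis(benzyloxy)-2-[4-(benzyloxy)phenyl]-4-[2-(benzyloxy)-4-{(1R)-1-[3,4-bis(benzyloxy)phenyl]prop-2-yn-1-yloxy}-5-vinylphenyl]chromane F3. Semihydrogenation of the alkyne (H2, Pd/CaCO3 poisoned with Pb(OAc)2, quinoline) would give (2R,3S,4S)-3,7-bis(benzyloxy)-2-[4-(benzyloxy)phenyl]-4-[2-(benzyloxy)-4-{(1R)-1-[3,4-bis(benzyloxy)phenyl]prop-2-en-1-yloxy}-5-vinylphenyl]chromane F4. Ring-closing metathesis with second-generation Grubbs catalyst RuCl2(=CHPh)(PCy3)(H2IMes) would then close C3=C4 and give 20.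

**Step 12.** The likely failures are competing C-propargylation of the electron-rich ring D (Friedel–Crafts attack of the resorcinol-type ring on the allenylidene), a racemic background substitution through ionisation of the electron-rich acetate, and loss of catalyst control on the large chiral phenol. The fallback sets out from 17 (with 15) and returns at 19, moving the stereo-determining event to an enzymatic resolution. Acylation of 17 with vinyl acetate and immobilised Candida antarctica lipase B should, by the usual empirical rule for secondary alcohols, convert the R enantiomer into (1R)-1-[3,4-bis(benzyloxy)phenyl]prop-2-yn-1-yl acetate F6 and leave (1S)-1-[3,4-bis(benzyloxy)phenyl]prop-2-yn-1-ol F5. After separation, Mitsunobu etherification of F5 with 15 (PPh3, diisopropyl azodicarboxylate, toluene, 0 °C) would give 19 with inversion and with exclusive O-alkylation.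

**Step 5.** The likely failures are enolisation of the flavanone instead of addition, and β-elimination of the ring C phenoxide from the enolate, which would lower conversion and erode the configuration at C2. The fallback sets out from 4 and 7 and returns at 11, replacing carbonyl addition by cross-coupling and skipping 10 and step 6. Treatment of 4 with Tf2O and 2,6-di-tert-butyl-4-methylpyridine would give (2S)-7-(benzyloxy)-2-[4-(benzyloxy)phenyl]-2H-chromen-4-yl trifluoromethanesulfonate F7 without an enolate. Borylation of 7 (bis(pinacolato)diboron, PdCl2(dppf) with dppf = 1,1'-bis(diphenylphosphino)ferrocene, KOAc, dioxane) would give 2-{2-(benzyloxy)-4-[(triisopropylsilyl)oxy]phenyl}-4,4,5,5-tetramethyl-1,3,2-dioxaborolane F8. Suzuki coupling of F7 with F8 (Pd(PPh3)4, K3PO4, dioxane) would give 11.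

**Step 14.** The likely failures are incomplete regiocontrol of boron delivery (some boron at benzylic C4) and incomplete facial selectivity, and slow hydroboration next to the bulky upper unit. The fallback sets out from 20 and returns at 22, oxygenating both alkene carbons and then removing the benzylic oxygen. Dihydroxylation anti to ring E (OsO4 cat., N-methylmorpholine N-oxide, acetone/H2O) would give (2S,3R,4R)-7-(benzyloxy)-2-[3,4-bis(benzyloxy)phenyl]-6-{(2R,3S,4S)-3,7-bis(benzyloxy)-2-[4-(benzyloxy)phenyl]chroman-4-yl}chromane-3,4-diol F9. Ionic hydrogenation of the benzylic C4 hydroxyl (Et3SiH, BF3·OEt2, CH2Cl2, −78 °C) would give 22.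

## Further compounds

F1 | step 13 | 4-(benzyloxy)-5-{(2R,3S,4S)-3,7-bis(benzyloxy)-2-[4-(benzyloxy)phenyl]chroman-4-yl}-2-hydroxybenzaldehyde | c1ccccc1COc1ccc([C@H]2Oc3cc(OCc4ccccc4)ccc3[C@@H](c3cc(C=O)c(O)cc3OCc3ccccc3)[C@@H]2OCc2ccccc2)cc1
F2 | step 13 | 5-(benzyloxy)-4-{(2R,3S,4S)-3,7-bis(benzyloxy)-2-[4-(benzyloxy)phenyl]chroman-4-yl}-2-vinylphenol | c1ccccc1COc1ccc([C@H]2Oc3cc(OCc4ccccc4)ccc3[C@@H](c3cc(C=C)c(O)cc3OCc3ccccc3)[C@@H]2OCc2ccccc2)cc1
F3 | step 13 | (2R,3S,4S)-3,7-bis(benzyloxy)-2-[4-(benzyloxy)phenyl]-4-[2-(benzyloxy)-4-{(1R)-1-[3,4-bis(benzyloxy)phenyl]prop-2-yn-1-yloxy}-5-vinylphenyl]chromane | c1ccccc1COc1ccc([C@H]2Oc3cc(OCc5ccccc5)ccc3[C@@H](c3cc(C=C)c(O[C@H](C#C)c4ccc(OCc5ccccc5)c(OCc5ccccc5)c4)cc3OCc5ccccc5)[C@@H]2OCc5ccccc5)cc1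
F4 | step 13 | (2R,3S,4S)-3,7-bis(benzyloxy)-2-[4-(benzyloxy)phenyl]-4-[2-(benzyloxy)-4-{(1R)-1-[3,4-bis(benzyloxy)phenyl]prop-2-en-1-yloxy}-5-vinylphenyl]chromane | c1ccccc1COc1ccc([C@H]2Oc3cc(OCc5ccccc5)ccc3[C@@H](c3cc(C=C)c(O[C@H](C=C)c4ccc(OCc5ccccc5)c(OCc5ccccc5)c4)cc3OCc5ccccc5)[C@@H]2OCc5ccccc5)cc1
F5 | step 12 | (1S)-1-[3,4-bis(benzyloxy)phenyl]prop-2-yn-1-ol | O[C@@H](C#C)c1ccc(OCc2ccccc2)c(OCc2ccccc2)c1
F6 | step 12 | (1R)-1-[3,4-bis(benzyloxy)phenyl]prop-2-yn-1-yl acetate | CC(=O)O[C@H](C#C)c1ccc(OCc2ccccc2)c(OCc2ccccc2)c1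
F7 | step 5 | (2S)-7-(benzyloxy)-2-[4-(benzyloxy)phenyl]-2H-chromen-4-yl trifluoromethanesulfonate | c1ccccc1COc1ccc([C@H]2Oc3cc(OCc4ccccc4)ccc3C(OS(=O)(=O)C(F)(F)F)=C2)cc1
F8 | step 5 | 2-{2-(benzyloxy)-4-[(triisopropylsilyl)oxy]phenyl}-4,4,5,5-tetramethyl-1,3,2-dioxaborolane | CC(C)[Si](Oc1ccc(B2OC(C)(C)C(C)(C)O2)c(OCc2ccccc2)c1)(C(C)C)C(C)C
F9 | step 14 | (2S,3R,4R)-7-(benzyloxy)-2-[3,4-bis(benzyloxy)phenyl]-6-{(2R,3S,4S)-3,7-bis(benzyloxy)-2-[4-(benzyloxy)phenyl]chroman-4-yl}chromane-3,4-diol | c1ccccc1COc1ccc([C@H]2Oc3cc(OCc5ccccc5)ccc3[C@@H](c3cc4c(cc3OCc5ccccc5)O[C@@H](c3ccc(OCc5ccccc5)c(OCc5ccccc5)c3)[C@H](O)[C@@H]4O)[C@@H]2OCc5ccccc5)cc1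
A1 | alternative 1 | ring D ortho-hydroxybenzyl p-tolyl sulfone of the protected upper flavan (sulfonylmethyl group ortho to the free phenol, para to the benzyloxy group) | c1ccccc1COc1ccc([C@H]2Oc3cc(OCc5ccccc5)ccc3[C@@H](c3cc(CS(=O)(=O)c6ccc(C)cc6)c(O)cc3OCc5ccccc5)[C@@H]2OCc5ccccc5)cc1
A2 | alternative 1 | 2-(benzyloxy)acetaldehyde | O=CCOCc1ccccc1
A3 | alternative 1 | protected upper flavan linked to C6 of a 3,7-bis(benzyloxy)chroman-2-ol (lactol epimers) | c1ccccc1COc1ccc([C@H]2Oc3cc(OCc5ccccc5)ccc3[C@@H](c3cc4c(cc3OCc5ccccc5)OC(O)[C@@H](OCc5ccccc5)C4)[C@@H]2OCc5ccccc5)cc1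
A4 | alternative 2 | (E)-diazomethyl enone carrying the C4–C3–C2 chain with the protected lower flavan on C4 | [N-]=[N+]=CC(=O)/C=C/[C@@H](c3cc4c(cc3OCc5ccccc5)O[C@@H](c3ccc(OCc5ccccc5)c(OCc5ccccc5)c3)[C@@H](OCc5ccccc5)C4)[C@H](OCc5ccccc5)C(O[Si](C)(C)C(C)(C)C)c1ccc(OCc5ccccc5)cc1
A5 | alternative 2 | (ethynyloxy)triisopropylsilane | C#CO[Si](C(C)C)(C(C)C)C(C)C
A6 | alternative 2 | ring A phenol (free C8a hydroxyl, C7 triisopropylsilyl ether) carrying the C4–C3–C2 chain with the protected lower flavan on C4 | Oc1cc(O[Si](C(C)C)(C(C)C)C(C)C)ccc1[C@@H](c3cc4c(cc3OCc5ccccc5)O[C@@H](c3ccc(OCc5ccccc5)c(OCc5ccccc5)c3)[C@@H](OCc5ccccc5)C4)[C@H](OCc5ccccc5)C(O[Si](C)(C)C(C)(C)C)c1ccc(OCc5ccccc5)cc1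
A7 | alternative 3 | ortho-hydroxybenzhydrol from ring A (2-hydroxy-4-benzyloxyphenyl) and C6 of the protected lower flavan (carbinol epimers) | Oc1cc(OCc5ccccc5)ccc1C(O)c3cc4c(cc3OCc5ccccc5)O[C@@H](c3ccc(OCc5ccccc5)c(OCc5ccccc5)c3)[C@@H](OCc5ccccc5)C4
A8 | alternative 3 | (E)-2-[4-(benzyloxy)styryl]-4,4,5,5-tetramethyl-1,3,2-dioxaborolane | CC1(C)OB(/C=C/c2ccc(OCc3ccccc3)cc2)OC1(C)C
A9 | alternative 3 | 2,3-trans-3,4-trans 3-boryl-2,4-diarylchroman (protected dimer with a pinacolboronate at upper C3) | c1ccccc1COc1ccc([C@H]2Oc3cc(OCc5ccccc5)ccc3[C@@H](c3cc4c(cc3OCc5ccccc5)O[C@@H](c3ccc(OCc5ccccc5)c(OCc5ccccc5)c3)[C@@H](OCc5ccccc5)C4)[C@@H]2B6OC(C)(C)C(C)(C)O6)cc1
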